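Readings and results come from a simulation from invented constants; scatter was added.

1. If no catalyst were lost, the rate at 20% conversion would follow the catalyst charge, and the factor on going to 400 mM would be 10.0, the zero of the scale.

| flask | starting material | reagent | capture agent | free catalyst | remark |
|---|---|---|---|---|---|
| north-east | 0.54 M | 1.2 M | 0.80 M | 40 mM | run made earlier |
| west | 1.2 M | 1.2 M | 0.80 M | 40 mM | run made earlier |
| south-east | 0.80 M | 1.2 M | 0.80 M | 20 mM | run made earlier |
| flask | 0.80 M | 1.20 M | 0.800 M | 40 mM |  |

| run | time / min | target / % | starting material / % |
|---|---|---|---|
| north-east | 0.667 | 14.5 | 84.2 |
| north-east | 1.33 | 26.7 | 72.7 |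
| north-east | 2.00 | 36.4 | 63.8 |
| north-east | 2.50 | 42.6 | 57.4 |
| west | 0.200 | 2.4 | 97.2 |
| west | 0.417 | 3.7 | 95.8 |
| west | 1.00 | 10.8 | 89.0 |
| west | 2.50 | 23.6 | 75.9 |
| south-east | 0.200 | 1.8 | 98.2 |
| south-east | 0.417 | 2.7 | 96.8 |
| south-east | 1.00 | 7.8 | 92.9 |
| south-east | 2.50 | 15.8 | 83.4 |

(standard deviation of a reading: 0.5 percentage points)

- steps under discussion: catalyst intermediate A <-> by-product + catalyst intermediate B; reagent + free catalyst -> catalyst intermediate A; starting material + catalyst intermediate B -> catalyst intermediate C; capture agent + catalyst intermediate B -> trapped intermediate; catalyst intermediate C -> free catalyst + target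
- no earlier run changes the charge of reagent; that part of a forecast is a guess

- factor on the rate of making target when 20% of the starting material are converted if reagent is charged twice over
- factor on the rate when 20% of the starting material are converted if free catalyst is charged at 400 mM instead

2. Catalyst leaves the round when catalyst intermediate B meets capture agent instead of starting material. The loss per turnover is then the selectivity factor times [capture agent]/[starting material], and the ratio asked for is the zero times exp(loss per turnover × difference in turnovers).

3. The charges are exact: 4.00 turnovers at 40 mM against 0.400 at 400 mM. In this reckoning about 86.7% of the reagent charge stands at 20% conversion at either catalyst charge, so reagent cancels from the ratio. The two charges lie 3.60 turnovers apart, so a change of one point in the loss per turnover moves the ratio by about 3.60%, and the loss is the number to know, to a point or two.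

4. The north-east run shows it best, its [capture agent]/[starting material] being higher than in the other runs. Its turnover rate reads 2.71 /min up to 1.33 min and 1.83 /min from there to 2.50 min, with midpoints 2.88 turnovers apart. Assuming here that the rate follows reagent, the fall in reagent takes a factor 1.11 out of that drop, leaving a loss of 0.0983 per turnover. This gives a reading of 0.0482 for the selectivity factor, capture agent against starting material at equal concentration.

5. For the flask this reading gives an estimated loss of 0.0536 per turnover on the way to 20%, so this reckoning gives a ratio of 12.1, with a guess of two for doubled reagent.

6. The forecast gives 1.4 and 15, from “about 10% loss per turnover”; its ratio stands higher than the reckoning above.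

The flask gives 1.99 for doubled reagent and 11.8 for 400 mM of free catalyst.

    catalyst intermediate A ⇌ by-product + catalyst intermediate B (K = 0.520 M, k = 4.97 /s)
    reagent + free catalyst → catalyst intermediate A (k = 0.0556 /M/s)
    starting material + catalyst intermediate B → catalyst intermediate C (k = 3.08 /M/s)
    capture agent + catalyst intermediate B → trapped intermediate (k = 0.127 /M/s)
    catalyst intermediate C → free catalyst + target (k = 1.74 /s)

That ratio stands above the zero, and after 1.50 min the flask holds 20.2% of its catalyst as trapped intermediate. Carried to the end of the flask, the selectivity factor puts the catalyst fully trapped when selectivity factor × [capture agent] × ln(charged/remaining starting material) equals the catalyst charge, which means at 35.5% of the starting material left. After 30.0 min the flask holds 99.7% of its catalyst as trapped intermediate and 28.9% of its starting material.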